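I decide to reckon this flask by its charges and not by a rate.

the same everywhere: L 0.19 M

| flask | G | remark | time |
|---|---|---|---|
| ochre | 0.152 M | the very flask that is asked about, followed so far |  |
| red | 0.23 M | run made earlier |  |
| flask | 0.152 M |  | 3.0 d |

ochre run (percent of the L charged): time / h: J / % = 6.00: 78.1; 10.0: 79.5; 15.0: 79.5; 25.0: 80.6; 40.0: 78.9; 72.0: 80.5

red run (percent of the L charged): time / min: J / % = 8.00: 0.5; 12.0: 3.2; 20.0: 0; 40.0: 5.7; 60.0: 12.4; 90.0: 19.6

(scatter of a reading: 1 percentage point)

- birch: at 3.0 d take out 90% of the J then present, then wait 3.0 d
- elm: at 3.0 d add G, 50.0% of the amount charged, then wait 3.0 d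
- maple: change nothing and wait 3.0 d more

- solid, in amounts per volume of the solution: L
- removed J is counted in
- candidate steps: E -> Q; G -> Z; Q + Z -> J; L <-> E
- at the start none of L is in solution
- additions bring no volume worth counting

- J, in percent of the L first charged, at 3.0 d
- the option that brings most further J ("none" if no option brings more than 2 percentage points) (birch / elm / maple / none)
- J present, with what was taken out counted in, in percent of the L first charged, after birch
- J present, with what was taken out counted in, in percent of the L first charged, after maple

The candidate steps make each J from one Q and one Z, so each J costs one L and one G. The flask holds less G than L, so I take G as the limiting reagent and carry the ceiling, c(G) over c(L) at the start, in percent of the L charged: 80.0%. The share of L left without a partner is then 20.0%.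

The ochre readings agree: from 10.0 h to 72.0 h they lie between 78.9% and 80.6%, with a scatter of 1 percentage point. But the red run reads 19.6% at 90.0 min, its last reading, so it shows a slow start and, up to there, no plateau.

So I commit to the ceiling for now. Q + Z -> J is written one way, so birch frees no G, and maple adds none. Elm adds 0.0760 M of G, more than the 0.0380 M of L without a partner, so L becomes the limit.

The forecast gives 80% now, 80% after birch, 80% after maple, and elm as best, holding that “the plateau is most simply explained by G running out”.

The flask gives 80.0% at 3.0 d; elm brings 20 points more, birch 0 points and maple 0 points.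

    E → Q (k = 3.20 × 10⁻⁴ s⁻¹)
    G → Z (k = 6.30 × 10⁻⁴ s⁻¹)
    Q + Z → J (k = 0.00800 M⁻¹ s⁻¹)
    L ⇌ E, rate k4*(cs4 - [E]) while solid is left; crystals form when [E] > cs4 (solubility = 30.0 mM, k = 0.00370 s⁻¹)

In the flask J stands at the ceiling of 80.0%, and at 72.0 h Q holds 20.0% of the L charged. For the neighbour flask with L at 0.76 M, the same G gives a ceiling of 20.0%, and that flask gives 20.0%.

The readings were generated by integration with made-up constants; the scatter is artificial.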